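**Assumption:** the target has no stereocentre (each quaternary ring carbon carries two methyl groups), so it is achiral and there is no enantiomer to select; the SMILES is one of several equivalent enol tautomers.

## Retrosynthetic overview

1. Cut the central aryl–CH2–aryl bond last: the target is two identical "filicinic–CH2–phloroglucinol" halves joined by formaldehyde.
2. Cut each half at the filicinic C–CH2–aryl bond: the aminomethyl (Mannich) salt of propionylfilicinic acid plus propionylphloroglucinol (flopropione).
3. Propionylfilicinic acid comes from C-propionylation of filicinic acid, whose triketone ring is closed by an intramolecular Claisen condensation of an acyclic diketo ester (methyl acetoacetate, MeI, AcCl).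
4. Flopropione comes from Friedel–Crafts propionylation of phloroglucinol; the benzene ring is taken intact from resorcinol and gains its third oxygen by meta C–H borylation/oxidation.
5. Ring order: the filicinic ring (step 3) is the only ring constructed; the aromatic ring is never built, and no ring is formed after the two branches meet.

## Route

**Step 1**
Reactants: 1 methyl acetoacetate (methyl 3-oxobutanoate)
Product: 2 methyl 2,2-dimethyl-3-oxobutanoate
Conditions: MeI (2.5 equiv), K2CO3 (3 equiv), acetone, reflux, 24 h
Reagents that add atoms: iodomethane, CI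
Why: Double SN2 C-alkylation of the β-keto ester enolate installs the gem-dimethyl carbon and removes the last acidic C–H between the carbonyls, so later enolisation can only occur at the ketone methyl group.

**Step 2**
Reactants: 2 methyl 2,2-dimethyl-3-oxobutanoate
Product: 3 methyl 2,2-dimethyl-3,5-dioxohexanoate
Conditions: 2 (2.0 equiv), LiHMDS (2.1 equiv), toluene–THF, 0 °C; AcCl (1.0 equiv), 0 °C, 10 min; 1 M HCl (excess 2 recovered by distillation)
Reagents that add atoms: acetyl chloride, CC(=O)Cl
Why: Crossed Claisen-type C-acylation of the only possible lithium enolate (ketone CH3 side); the second enolate equivalent deprotonates the more acidic 1,3-diketone product, and the absence of alkoxide avoids retro-Claisen cleavage of the α,α-disubstituted keto ester.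

**Step 3**
Reactants: 3 methyl 2,2-dimethyl-3,5-dioxohexanoate
Product: 4 filicinic acid (3,5-dihydroxy-4,4-dimethylcyclohexa-2,5-dien-1-one; enol form of 2,2-dimethylcyclohexane-1,3,5-trione)
Conditions: LDA (3.0 equiv), THF, −78 °C → rt, 3 h; 2 M HCl
Reagents that add atoms: none
Why: The Hauser–Harris 1,3-diketone dianion attacks the ester through its terminal carbanion in a 6-exo intramolecular Claisen (Dieckmann-type) condensation, driven by loss of methoxide and formation of the stabilised trione dianion.

**Step 4**
Reactants: 4 filicinic acid
Product: 6 propionylfilicinic acid (3,5-dihydroxy-6,6-dimethyl-2-propanoylcyclohexa-2,4-dien-1-one), via enol propanoate 5 (not isolated)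
Conditions: EtCO2H (1.0 equiv), DCC (1.1 equiv), DMAP (0.3 equiv), CH2Cl2–THF, 0 °C → rt, 24 h
Reagents that add atoms: propanoic acid, CCC(=O)O
Why: Steglich O-acylation of the enol followed by DMAP-catalysed O→C acyl migration gives the chelated 2-acyl trione; the two ring CH positions of 4 are equivalent, and the more acidic, less nucleophilic product resists a second acylation.

**Step 5**
Reactants: 7 resorcinol (benzene-1,3-diol)
Product: 8 1,3-dimethoxybenzene
Conditions: MeI (2.5 equiv), K2CO3 (3 equiv), acetone, reflux, 16 h
Reagents that add atoms: iodomethane, CI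
Why: Williamson ether synthesis protects both phenols and leaves C5–H as the only ring C–H without an ortho substituent.

**Step 6**
Reactants: 8 1,3-dimethoxybenzene
Product: 10 3,5-dimethoxyphenol, via arylboronate 9 (not isolated)
Conditions: [Ir(OMe)(cod)]2 (1.5 mol %), dtbpy (3 mol %), B2pin2 (0.6 equiv), cyclohexane, 80 °C, 16 h; evaporate; Oxone (1.1 equiv), acetone–H2O, rt, 15 min
Reagents that add atoms: Oxone (potassium peroxymonosulfate), [K+].[O-]S(=O)(=O)OO (supplies the phenol oxygen); bis(pinacolato)diboron, CC1(C)OB(OC1(C)C)B1OC(C)(C)C(C)(C)O1 (supplies the boryl group of 9 only)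
Why: Sterically controlled iridium-catalysed C–H borylation takes place only at C5 (meta to both methoxy groups), and peroxymonosulfate oxidation of the C–B bond (1,2-aryl shift from boron to oxygen) gives the phenol.

**Step 7**
Reactants: 10 3,5-dimethoxyphenol
Product: 11 phloroglucinol (benzene-1,3,5-triol)
Conditions: BBr3 (3.0 equiv), CH2Cl2, −78 °C → rt, 12 h; H2O, 0 °C; EtOAc extraction
Reagents that add atoms: none
Why: Lewis-acid-mediated ether cleavage; bromide attacks the methyl group of the boron-complexed aryl methyl ether (SN2) and hydrolysis frees the triol.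

**Step 8**
Reactants: 11 phloroglucinol
Product: 12 flopropione (1-(2,4,6-trihydroxyphenyl)propan-1-one)
Conditions: EtCOCl (1.1 equiv), AlCl3 (4.0 equiv), PhNO2–CH2Cl2, 0 → 50 °C, 4 h; ice/1 M HCl
Reagents that add atoms: propanoyl chloride, CCC(=O)Cl
Why: Friedel–Crafts acylation of the very electron-rich ring at one of three equivalent positions; the chelated aryl ketone deactivates the ring so monoacylation dominates.

**Step 9**
Reactants: 6 propionylfilicinic acid; 12 flopropione
Product: 14 3,5-dihydroxy-6,6-dimethyl-2-propanoyl-4-[(2,4,6-trihydroxy-3-propanoylphenyl)methyl]cyclohexa-2,4-dien-1-one, via Mannich salt 13 (not isolated)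
Conditions: (i) 6 (1.0 equiv), Me2N=CH2+ I− (1.0 equiv), MeCN, 0 °C → rt, 1 h; (ii) 12 (3.0 equiv), MeCN, 80 °C, 4 h (excess 12 recovered by chromatography)
Reagents that add atoms: N,N-dimethylmethyleneiminium iodide (Eschenmoser's salt), C=[N+](C)C.[I-] (only its CH2 stays in 14)
Why: Mannich aminomethylation at the single free ring carbon of 6, then thermal loss of dimethylamine gives a transient 2-methylene trione that is trapped by an aromatic carbon of 12 (Michael/Friedel–Crafts alkylation); consuming 6 before heating prevents its homodimer, and excess 12 suppresses double alkylation.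

**Step 10**
Reactants: 14 (2 equiv)
Product: 15 target: bis{2,4,6-trihydroxy-5-propanoyl-3-[(2,6-dihydroxy-3,3-dimethyl-4-oxo-5-propanoylcyclohexa-1,5-dien-1-yl)methyl]phenyl}methane (filicinic–CH2–phloroglucinol–CH2–phloroglucinol–CH2–filicinic; no stereocentres)
Conditions: 37 % aq. HCHO (0.5 equiv), 1 % aq. NaOH (4 equiv), N2, 0 °C → rt, 20 min; 1 M HCl to pH 2
Reagents that add atoms: formaldehyde, C=O
Why: Base-mediated hydroxymethylation (Lederer–Manasse) of the one remaining aromatic C–H, dehydration to an o-quinone methide and conjugate addition of a second phenolate join the two halves; no reactive C–H is left afterwards, so the reaction stops at the tetramer.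

## Compound list

1 | methyl acetoacetate (methyl 3-oxobutanoate) | CC(=O)CC(=O)OC | starting material
2 | methyl 2,2-dimethyl-3-oxobutanoate | CC(=O)C(C)(C)C(=O)OC | intermediate
3 | methyl 2,2-dimethyl-3,5-dioxohexanoate | CC(=O)CC(=O)C(C)(C)C(=O)OC | intermediate
4 | filicinic acid (3,5-dihydroxy-4,4-dimethylcyclohexa-2,5-dien-1-one) | CC1(C)C(O)=CC(=O)C=C1O | intermediate
5 | enol propanoate of filicinic acid (5-hydroxy-4,4-dimethyl-3-oxocyclohexa-1,5-dien-1-yl propanoate; its regioisomeric enol ester converges on the same product) | CCC(=O)OC1=CC(=O)C(C)(C)C(O)=C1 | intermediate (not isolated)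
6 | propionylfilicinic acid (3,5-dihydroxy-6,6-dimethyl-2-propanoylcyclohexa-2,4-dien-1-one) | CCC(=O)C1=C(O)C=C(O)C(C)(C)C1=O | intermediate
7 | resorcinol (benzene-1,3-diol) | Oc1cccc(O)c1 | starting material
8 | 1,3-dimethoxybenzene | COc1cccc(OC)c1 | intermediate
9 | 2-(3,5-dimethoxyphenyl)-4,4,5,5-tetramethyl-1,3,2-dioxaborolane | COc1cc(OC)cc(c1)B1OC(C)(C)C(C)(C)O1 | intermediate (not isolated)
10 | 3,5-dimethoxyphenol | COc1cc(O)cc(OC)c1 | intermediate
11 | phloroglucinol (benzene-1,3,5-triol) | Oc1cc(O)cc(O)c1 | intermediate
12 | flopropione (1-(2,4,6-trihydroxyphenyl)propan-1-one) | CCC(=O)c1c(O)cc(O)cc1O | intermediate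
13 | Mannich salt: 4-[(dimethylammonio)methyl]-3,5-dihydroxy-6,6-dimethyl-2-propanoylcyclohexa-2,4-dien-1-one iodide | CCC(=O)C1=C(O)C(C[NH+](C)C)=C(O)C(C)(C)C1=O.[I-] | intermediate (not isolated)
14 | 3,5-dihydroxy-6,6-dimethyl-2-propanoyl-4-[(2,4,6-trihydroxy-3-propanoylphenyl)methyl]cyclohexa-2,4-dien-1-one | CCC(=O)C1=C(O)C(Cc2c(O)cc(O)c(C(=O)CC)c2O)=C(O)C(C)(C)C1=O | intermediate
15 | target (CNP0541376.0; achiral) | CCC(=O)C1=C(O)C(Cc2c(O)c(Cc3c(O)c(CC4=C(O)C(C)(C)C(=O)C(C(=O)CC)=C4O)c(O)c(C(=O)CC)c3O)c(O)c(C(=O)CC)c2O)=C(O)C(C)(C)C1=O | target

## Step count and risk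

Total step count: 10.
Longest linear sequence: 6 steps (1–4, 9, 10; the resorcinol branch 5–8, 9, 10 is equally long).

**Three steps most likely to fail**

Step 3 (ring closure to filicinic acid). The dianion may react intermolecularly or close through oxygen to a pyrandione, and the ester is neopentyl-like. The fallback abandons the acyclic ring construction and sets out from 12. Flopropione 12 is treated with MeI (2.5 equiv) and NaOMe (3 equiv) in MeOH at 0 °C → rt. This dearomatising double C-methylation of the phloroglucinolate at its free ring carbon gives propionylfilicinic acid directly, so the route is rejoined at 6 and step 4 is not needed. No compound outside the list is made (F0).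

Step 9 (cross-coupling of 6 and 12). 12 has two equivalent nucleophilic carbons, so over-alkylation to a trimer competes and the result depends on a statistical excess. The fallback inverts the order of bridge formation and sets out from 12. An excess of 12 (4 equiv) is condensed with aqueous formaldehyde (1 equiv) in cold dilute NaOH to give 3,3'-methylenebis(2,4,6-trihydroxypropiophenone) F1, and the unreacted 12 is recovered. F1 has exactly two free aromatic C–H bonds and is capped exhaustively with 2.2 equiv of Mannich salt 13 (made from 6 as in stage (i) of step 9) in MeCN at 80 °C. No mono/bis selectivity is needed at the valuable stage, and the route is rejoined at 15, bypassing 14 and step 10.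

Step 10 (alkaline formaldehyde dimerisation). In alkali the existing filicinic–CH2–aryl bridge of 14 can undergo retro-Michael scrambling (the "rottlerone change"), giving albaspidin-type and bis-phloroglucinol by-products. The fallback replaces the alkaline condensation with a stepwise, non-basic aminomethylation/displacement and sets out from 14. One half of the material is treated with Eschenmoser's salt (1.0 equiv, MeCN, rt) at its single free aromatic carbon to give the aryl Mannich salt of 14 F2. F2 is then heated with the second half of 14 (1.0 equiv) in MeCN at 80 °C, where amine loss gives an o-quinone methide that C-alkylates 14. The route is rejoined at 15.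

## Further compounds

F0 | step 3 | none | none
F1 | step 9 | 3,3'-methylenebis(2,4,6-trihydroxypropiophenone) (1,1'-[methylenebis(2,4,6-trihydroxy-3,1-phenylene)]di(propan-1-one)) | CCC(=O)c1c(O)cc(O)c(Cc2c(O)cc(O)c(C(=O)CC)c2O)c1O
F2 | step 10 | aryl Mannich salt of 14: 4-({3-[(dimethylammonio)methyl]-2,4,6-trihydroxy-5-propanoylphenyl}methyl)-3,5-dihydroxy-6,6-dimethyl-2-propanoylcyclohexa-2,4-dien-1-one iodide | CCC(=O)C1=C(O)C(Cc2c(O)c(C[NH+](C)C)c(O)c(C(=O)CC)c2O)=C(O)C(C)(C)C1=O.[I-]
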